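**Plan**
- Target: all-E (3R,3′R,6′R)-7,8-didehydro-β,ε-carotene-3,3′-diol. The retrosynthesis cuts C11′=C12′ and C11=C12 (two Wittig reactions) to give an ε-ring C15 phosphonium salt, the C10 trienedial and an acetylenic C15 phosphonium salt. The acetylenic ring is then cut at C4–C5 and C1–C6.
- Enabling feature: in the acetylenic ring the tetrasubstituted C5=C6 bond is conjugated to the C7≡C8 triple bond, so this enyne is what a 1,3-diyne leaves behind after one triple bond has reacted as a 2π partner. Ring atoms C4, C3(O), C2, C1 and both geminal methyl groups are the six carbons and the oxygen of mesityl oxide.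
- Forward, acetylenic half: (E)-3-methylpent-2-en-4-yn-1-ol → silyl ether → bromoalkyne → methyl-capped enediyne; mesityl oxide → 2-silyloxydiene; a cobalt-catalysed [4+2] builds the ring and the whole C15 skeleton; then desilylation, enzymatic reduction and salt formation.
- Forward, ε half and assembly: (R)-α-ionone → enzymatic 3-hydroxylation → vinyl addition → phosphonium salt; C15 + C10 (first Wittig), then C25 + C15 (second Wittig).
- Stereochemistry: C3 by ketoreductase reduction; C6′ from (R)-α-ionone; C3′ by P450 hydroxylation trans to the side chain; 9E from the commercial (E)-enynol; 13E, 13′E and 15E from the dialdehyde; 7′E from α-ionone; 9′E by crystallisation of the salt; 11E and 11′E by Wittig reaction plus thermal isomerisation.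

Key step: step 5

Assumption: (R)-α-ionone is taken as a purchasable single enantiomer (it is offered by fine-chemical suppliers and is otherwise obtainable from the racemate by established resolution).

**Step 1**
Reactants: 1 (2E)-3-methylpent-2-en-4-yn-1-ol
Product: 2 tert-butyl(dimethyl){[(2E)-3-methylpent-2-en-4-yn-1-yl]oxy}silane
Conditions: TBSCl, imidazole, CH2Cl2, 0 °C → rt
Reagents that add atoms: tert-butyldimethylsilyl chloride, CC(C)(C)[Si](C)(C)Cl
Why: Imidazole-promoted silyl ether formation masks the only protic group before the alkyne and cobalt chemistry and does not touch the E alkene.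

**Step 2**
Reactants: 2 tert-butyl(dimethyl){[(2E)-3-methylpent-2-en-4-yn-1-yl]oxy}silane
Product: 3 {[(2E)-5-bromo-3-methylpent-2-en-4-yn-1-yl]oxy}(tert-butyl)dimethylsilane
Conditions: NBS, AgNO3 (10 mol%), acetone, rt, dark
Reagents that add atoms: N-bromosuccinimide, BrN1C(=O)CCC1=O
Why: Silver-catalysed electrophilic bromination of a terminal alkyne runs through the silver acetylide and should leave the trisubstituted alkene and the silyl ether intact.

**Step 3**
Reactants: 3 {[(2E)-5-bromo-3-methylpent-2-en-4-yn-1-yl]oxy}(tert-butyl)dimethylsilane; 4 propyne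
Product: 5 tert-butyl(dimethyl){[(2E)-3-methylocta-2-en-4,6-diyn-1-yl]oxy}silane
Conditions: propyne (excess), CuCl (5 mol%), NH2OH·HCl, n-BuNH2, H2O/Et2O, 0 °C
Reagents that add atoms: none
Why: Cadiot–Chodkiewicz coupling of the copper acetylide of propyne with the bromoalkyne should give the unsymmetrical 1,3-diyne, the cheap volatile partner being used in excess.

**Step 4**
Reactants: 6 mesityl oxide (4-methylpent-3-en-2-one)
Product: 8 tert-butyl(dimethyl)[(4-methylpenta-1,3-dien-2-yl)oxy]silane, via lithium 4-methylpenta-1,3-dien-2-olate 7 (not isolated)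
Conditions: LDA, THF, −78 °C; TBSCl, DMPU, −78 °C → rt
Reagents that add atoms: tert-butyldimethylsilyl chloride, CC(C)(C)[Si](C)(C)Cl
Why: Kinetic deprotonation at the α′-methyl group followed by O-silylation (silyl enol ether formation) should give the cross-conjugated 2-silyloxydiene and not the through-conjugated isomer.

**Step 5**
Reactants: 5 tert-butyl(dimethyl){[(2E)-3-methylocta-2-en-4,6-diyn-1-yl]oxy}silane; 8 tert-butyl(dimethyl)[(4-methylpenta-1,3-dien-2-yl)oxy]silane
Product: 9 tert-butyl({(2E)-5-[4-{[tert-butyl(dimethyl)silyl]oxy}-2,6,6-trimethylcyclohexa-1,4-dien-1-yl]-3-methylpent-2-en-4-yn-1-yl}oxy)dimethylsilane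
Conditions: 8 (1.5 equiv), CoBr2(dppe) (10 mol%; dppe = Ph2PCH2CH2PPh2), Zn powder (20 mol%), ZnI2 (20 mol%), CH2Cl2, 25–40 °C
Reagents that add atoms: none
Why: Proposed new method: zinc reduces CoBr2(dppe) to a cationic monovalent cobalt species that binds diene and diyne; oxidative cyclisation joins the unsubstituted CH2 terminus of the diene (ring C4) to the methyl-bearing alkyne carbon (ring C5), and C–C reductive elimination from the resulting vinyl(allyl)cobalt intermediate joins the alkynyl-bearing carbon (ring C6) to the dimethyl-substituted allyl terminus (ring C1). The closest known reaction type is the cobalt-catalysed neutral [4+2] cycloaddition of 2-silyloxybuta-1,3-dienes with unactivated internal alkynes and 1,3-diynes to cyclohexa-1,4-dienyl silyl ethers; new is a diene terminus that carries two methyl groups and ends as a quaternary carbon next to a tetrasubstituted alkene. The one ring formed is six-membered and closes in an intermolecular [4+2] mode, the second bond at the tertiary allyl terminus in preference to the four-membered alternative at the silyloxy carbon; since the bonds form one after the other at the metal, the first from the unhindered vinyl end, the low s-cis population that blocks a thermal Diels–Alder reaction of this diene should weigh less. No stereocentre is created, ring C3 stays trigonal as the silyl enol ether until step 7, and the E alkene of the side chain is not involved. The step needs site selectivity (the methyl-capped triple bond, not the one flanked by the branched alkene), orientation (alkynyl group para to the silyloxy carbon, as in the known cases, with cobalt on the carbon conjugated to the second triple bond) and mono-addition (the remaining triple bond then lies between two fully substituted alkene carbons); all three rest on the steric difference between the two ends of the enediyne and on its polarisation.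

**Step 6**
Reactants: 9 tert-butyl({(2E)-5-[4-{[tert-butyl(dimethyl)silyl]oxy}-2,6,6-trimethylcyclohexa-1,4-dien-1-yl]-3-methylpent-2-en-4-yn-1-yl}oxy)dimethylsilane
Product: 10 4-[(3E)-5-hydroxy-3-methylpent-3-en-1-yn-1-yl]-3,5,5-trimethylcyclohex-3-en-1-one
Conditions: TBAF (2.2 equiv), AcOH (2.5 equiv), THF, 0 °C → rt
Reagents that add atoms: none
Why: Buffered fluoride cleaves both Si–O bonds (silyl ether and silyl enol ether cleavage), and the enolate is protonated at once at ring C2, so the β,γ-unsaturated ketone should be released near neutrality with the ring double bond still conjugated to the alkyne.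

**Step 7**
Reactants: 10 4-[(3E)-5-hydroxy-3-methylpent-3-en-1-yn-1-yl]-3,5,5-trimethylcyclohex-3-en-1-one
Product: 11 (1R)-4-[(3E)-5-hydroxy-3-methylpent-3-en-1-yn-1-yl]-3,5,5-trimethylcyclohex-3-en-1-ol
Conditions: ketoreductase (NADPH-dependent, short-chain dehydrogenase class, selected by screening for the R alcohol), NADP+ (cat.), i-PrOH (10 vol%), phosphate buffer pH 7.0, 30 °C
Reagents that add atoms: none
Why: Enzymatic asymmetric ketone reduction delivers hydride to one face of the ring carbonyl in an active site that tells the gem-dimethyl arm from the methyl-alkene arm, as such enzymes do for 2,2,6-trimethylcyclohexane-1,4-dione; this sets the R carbinol centre, and the neutral buffer should prevent migration of the ring double bond.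

**Step 8**
Reactants: 11 (1R)-4-[(3E)-5-hydroxy-3-methylpent-3-en-1-yn-1-yl]-3,5,5-trimethylcyclohex-3-en-1-ol
Product: 12 [(2E)-5-[(4R)-4-hydroxy-2,6,6-trimethylcyclohex-1-en-1-yl]-3-methylpent-2-en-4-yn-1-yl](triphenyl)phosphonium bromide
Conditions: Ph3P·HBr (1.05 equiv), CH2Cl2, 0 °C → rt
Reagents that add atoms: triphenylphosphine hydrobromide, Br.c1ccc(cc1)P(c1ccccc1)c1ccccc1
Why: Triphenylphosphine hydrobromide converts the primary allylic alcohol into the allylic phosphonium salt (acid-mediated allylic substitution), while the homoallylic secondary ring alcohol should stay untouched, as is usual for hydroxylated C15 Wittig salts.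

**Step 9**
Reactants: 13 (R)-α-ionone, (3E)-4-[(1R)-2,6,6-trimethylcyclohex-2-en-1-yl]but-3-en-2-one
Product: 14 (3E)-4-[(1R,4R)-4-hydroxy-2,6,6-trimethylcyclohex-2-en-1-yl]but-3-en-2-one
Conditions: cytochrome P450 BM3 (CYP102A1) variant selected for trans-3-hydroxylation of α-ionone, air, NADP+ (cat.), alcohol dehydrogenase/i-PrOH for NADPH recycling, phosphate buffer pH 7.5, 25 °C
Reagents that add atoms: dioxygen, O=O
Why: Enzymatic C–H hydroxylation (P450 monooxygenase, hydrogen abstraction and oxygen rebound) at the allylic ring methylene C3 occurs on the face opposite the side chain at C6, so the enzyme pocket and the existing 6R centre together set 3R (trans), a selectivity that chemical allylic oxidants do not offer.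

**Step 10**
Reactants: 14 (3E)-4-[(1R,4R)-4-hydroxy-2,6,6-trimethylcyclohex-2-en-1-yl]but-3-en-2-one
Product: 15 (1E)-1-[(1R,4R)-4-hydroxy-2,6,6-trimethylcyclohex-2-en-1-yl]-3-methylpenta-1,4-dien-3-ol (both epimers at the new carbinol carbon)
Conditions: vinylMgBr (3 equiv), THF, −20 → 0 °C; aq. NH4Cl
Reagents that add atoms: vinylmagnesium bromide, C=C[Mg]Br
Why: Grignard 1,2-addition to the methyl enone, the first equivalent being consumed by the hydroxyl group; the new carbinol centre is formed without control and disappears in step 11.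

**Step 11**
Reactants: 15 (1E)-1-[(1R,4R)-4-hydroxy-2,6,6-trimethylcyclohex-2-en-1-yl]-3-methylpenta-1,4-dien-3-ol
Product: 16 [(2E,4E)-5-[(1R,4R)-4-hydroxy-2,6,6-trimethylcyclohex-2-en-1-yl]-3-methylpenta-2,4-dien-1-yl](triphenyl)phosphonium bromide
Conditions: Ph3P·HBr (1.0 equiv), CH2Cl2, −10 → 0 °C; recrystallisation
Reagents that add atoms: triphenylphosphine hydrobromide, Br.c1ccc(cc1)P(c1ccccc1)c1ccccc1
Why: Acid-promoted ionisation of the tertiary bis-allylic carbinol and capture of the pentadienyl cation by triphenylphosphine at the primary terminus (allylic transposition to the Wittig salt) should give the conjugated salt, the favoured 2E isomer being secured by crystallisation, while low temperature and one equivalent of acid spare the secondary allylic ring alcohol.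

**Step 12**
Reactants: 12 [(2E)-5-[(4R)-4-hydroxy-2,6,6-trimethylcyclohex-1-en-1-yl]-3-methylpent-2-en-4-yn-1-yl](triphenyl)phosphonium bromide; 17 (2E,4E,6E)-2,7-dimethylocta-2,4,6-trienedial
Product: 20 (2E,4E,6E,8E,10E)-13-[(4R)-4-hydroxy-2,6,6-trimethylcyclohex-1-en-1-yl]-2,7,11-trimethyltrideca-2,4,6,8,10-pentaen-12-ynal, via allylic phosphorus ylide 18 (not isolated), via minor 8Z aldehyde isomer 19 (not isolated)
Conditions: 17 (2.5 equiv), NaOMe, MeOH/CH2Cl2, 0 °C → rt; then toluene, 80 °C, dark
Reagents that add atoms: none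
Why: Wittig olefination of the semi-stabilised allylic ylide with an excess of the symmetrical dialdehyde should give the mono-adduct, and brief heating converts the sterically hindered cis portion of the new double bond (carotenoid C11=C12) into the E isomer.

**Step 13**
Reactants: 20 (2E,4E,6E,8E,10E)-13-[(4R)-4-hydroxy-2,6,6-trimethylcyclohex-1-en-1-yl]-2,7,11-trimethyltrideca-2,4,6,8,10-pentaen-12-ynal; 16 [(2E,4E)-5-[(1R,4R)-4-hydroxy-2,6,6-trimethylcyclohex-2-en-1-yl]-3-methylpenta-2,4-dien-1-yl](triphenyl)phosphonium bromide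
Product: 23 (all-E,3R,3′R,6′R)-7,8-didehydro-β,ε-carotene-3,3′-diol, via dienyl phosphorus ylide 21 (not isolated), via minor 11′Z isomer 22 (not isolated)
Conditions: 16 (1.3 equiv), NaOMe, MeOH/CH2Cl2, 0 °C → rt; then EtOH, 70 °C, dark, N2
Reagents that add atoms: none
Why: The second Wittig olefination joins the halves at C11′=C12′ with both hydroxyl groups free; the hindered 11′Z portion is isomerised thermally, while the unhindered trisubstituted double bonds, including 9E next to the triple bond, are not expected to move under these mild conditions.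

**Compound list**
1 | (2E)-3-methylpent-2-en-4-yn-1-ol | C#C/C(C)=C/CO | starting material
2 | tert-butyl(dimethyl){[(2E)-3-methylpent-2-en-4-yn-1-yl]oxy}silane | C#C/C(C)=C/CO[Si](C)(C)C(C)(C)C | intermediate
3 | {[(2E)-5-bromo-3-methylpent-2-en-4-yn-1-yl]oxy}(tert-butyl)dimethylsilane | BrC#C/C(C)=C/CO[Si](C)(C)C(C)(C)C | intermediate
4 | propyne | CC#C | starting material
5 | tert-butyl(dimethyl){[(2E)-3-methylocta-2-en-4,6-diyn-1-yl]oxy}silane | CC#CC#C/C(C)=C/CO[Si](C)(C)C(C)(C)C | intermediate
6 | mesityl oxide (4-methylpent-3-en-2-one) | CC(=O)C=C(C)C | starting material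
7 | lithium 4-methylpenta-1,3-dien-2-olate | [Li]OC(=C)C=C(C)C | intermediate
8 | tert-butyl(dimethyl)[(4-methylpenta-1,3-dien-2-yl)oxy]silane | C=C(O[Si](C)(C)C(C)(C)C)C=C(C)C | intermediate
9 | tert-butyl({(2E)-5-[4-{[tert-butyl(dimethyl)silyl]oxy}-2,6,6-trimethylcyclohexa-1,4-dien-1-yl]-3-methylpent-2-en-4-yn-1-yl}oxy)dimethylsilane | CC1=C(C#C/C(C)=C/CO[Si](C)(C)C(C)(C)C)C(C)(C)C=C(O[Si](C)(C)C(C)(C)C)C1 | intermediate
10 | 4-[(3E)-5-hydroxy-3-methylpent-3-en-1-yn-1-yl]-3,5,5-trimethylcyclohex-3-en-1-one | CC1=C(C#C/C(C)=C/CO)C(C)(C)CC(=O)C1 | intermediate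
11 | (1R)-4-[(3E)-5-hydroxy-3-methylpent-3-en-1-yn-1-yl]-3,5,5-trimethylcyclohex-3-en-1-ol | OC/C=C(\C)C#CC1=C(C)C[C@@H](O)CC1(C)C | intermediate
12 | [(2E)-5-[(4R)-4-hydroxy-2,6,6-trimethylcyclohex-1-en-1-yl]-3-methylpent-2-en-4-yn-1-yl](triphenyl)phosphonium bromide | [Br-].c1ccccc1[P+](c1ccccc1)(c1ccccc1)C/C=C(\C)C#CC1=C(C)C[C@@H](O)CC1(C)C | intermediate
13 | (R)-α-ionone, (3E)-4-[(1R)-2,6,6-trimethylcyclohex-2-en-1-yl]but-3-en-2-one | CC1=CCCC(C)(C)[C@H]1/C=C/C(C)=O | starting material
14 | (3E)-4-[(1R,4R)-4-hydroxy-2,6,6-trimethylcyclohex-2-en-1-yl]but-3-en-2-one | CC1=C[C@H](O)CC(C)(C)[C@H]1/C=C/C(C)=O | intermediate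
15 | (1E)-1-[(1R,4R)-4-hydroxy-2,6,6-trimethylcyclohex-2-en-1-yl]-3-methylpenta-1,4-dien-3-ol (both carbinol epimers) | CC1=C[C@H](O)CC(C)(C)[C@H]1/C=C/C(C)(O)C=C | intermediate
16 | [(2E,4E)-5-[(1R,4R)-4-hydroxy-2,6,6-trimethylcyclohex-2-en-1-yl]-3-methylpenta-2,4-dien-1-yl](triphenyl)phosphonium bromide | CC1=C[C@H](O)CC(C)(C)[C@H]1/C=C/C(C)=C/C[P+](c1ccccc1)(c1ccccc1)c1ccccc1.[Br-] | intermediate
17 | (2E,4E,6E)-2,7-dimethylocta-2,4,6-trienedial | O=C/C(C)=C/C=C/C=C(\C)C=O | starting material
18 | ylide of 12, {(2E)-5-[(4R)-4-hydroxy-2,6,6-trimethylcyclohex-1-en-1-yl]-3-methylpent-2-en-4-yn-1-ylidene}(triphenyl)phosphorane (drawn as the zwitterion) | [CH-](/C=C(\C)C#CC1=C(C)C[C@@H](O)CC1(C)C)[P+](c1ccccc1)(c1ccccc1)c1ccccc1 | intermediate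
19 | (2E,4E,6E,8Z,10E)-13-[(4R)-4-hydroxy-2,6,6-trimethylcyclohex-1-en-1-yl]-2,7,11-trimethyltrideca-2,4,6,8,10-pentaen-12-ynal (carotenoid 11Z isomer of 20) | O=C/C(C)=C/C=C/C=C(C)/C=C\C=C(/C)C#CC1=C(C)C[C@@H](O)CC1(C)C | intermediate
20 | (2E,4E,6E,8E,10E)-13-[(4R)-4-hydroxy-2,6,6-trimethylcyclohex-1-en-1-yl]-2,7,11-trimethyltrideca-2,4,6,8,10-pentaen-12-ynal | O=C/C(C)=C/C=C/C=C(C)/C=C/C=C(\C)C#CC1=C(C)C[C@@H](O)CC1(C)C | intermediate
21 | ylide of 16, {(2E,4E)-5-[(1R,4R)-4-hydroxy-2,6,6-trimethylcyclohex-2-en-1-yl]-3-methylpenta-2,4-dien-1-ylidene}(triphenyl)phosphorane (drawn as the zwitterion) | CC1=C[C@H](O)CC(C)(C)[C@H]1/C=C/C(C)=C/[CH-][P+](c1ccccc1)(c1ccccc1)c1ccccc1 | intermediate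
22 | (11′Z,3R,3′R,6′R)-7,8-didehydro-β,ε-carotene-3,3′-diol | CC1=C[C@H](O)CC(C)(C)[C@H]1/C=C/C(C)=C/C=C\C(C)=C\C=C\C=C(C)\C=C\C=C(/C)C#CC1=C(C)C[C@@H](O)CC1(C)C | intermediate
23 | (all-E,3R,3′R,6′R)-7,8-didehydro-β,ε-carotene-3,3′-diol | CC1=C[C@H](O)CC(C)(C)[C@H]1/C=C/C(C)=C/C=C/C(C)=C/C=C/C=C(C)/C=C/C=C(\C)C#CC1=C(C)C[C@@H](O)CC1(C)C | target

**Step count**
Total: 13 steps. Longest linear sequence: 9 steps (steps 1, 2, 3, 5, 6, 7, 8, 12, 13).

**Steps most likely to fail**

Step 5 (proposed new method). The hindered diene may fail to enter the cobalt cycle, the cycloaddition may occur at the other triple bond or with the opposite orientation, or the diyne may cyclotrimerise. The fallback keeps the same two ring bonds but forms them by a known polar, Lewis-acid-promoted Diels–Alder reaction of a hindered 2-silyloxydiene with an acetylenic aldehyde. It sets out from 8 and returns at 9. Diene 8 and commercial but-2-ynal would be combined with Me2AlCl (or the AlBr3/AlMe3 couple) in CH2Cl2 at −40 to 0 °C to give 4-{[tert-butyl(dimethyl)silyl]oxy}-2,6,6-trimethylcyclohexa-1,4-diene-1-carbaldehyde F1. Both donor groups of the diene direct its CH2 terminus to the methyl-bearing β-carbon of the ynal. Colvin rearrangement (Me3SiCHN2, LDA, THF, −78 → 0 °C) would turn the aldehyde into tert-butyl[(4-ethynyl-3,3,5-trimethylcyclohexa-1,4-dien-1-yl)oxy]dimethylsilane F2. The coupling partner would come from but-2-yn-1-ol by silylation to tert-butyl(but-2-yn-1-yloxy)dimethylsilane F3, then hydrozirconation with Cp2Zr(H)Cl and iodination to tert-butyl{[(2E)-3-iodobut-2-en-1-yl]oxy}dimethylsilane F4. Sonogashira coupling of F2 with F4 (Pd(PPh3)4, CuI, i-Pr2NH, rt) would give 9.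

Step 7. The enzyme may discriminate poorly between the two faces of a ketone whose arms differ only at the β-carbons, or the ring double bond may migrate into conjugation with the ketone before reduction. The fallback replaces asymmetric reduction by resolution. It sets out from 10 and returns at 11. Reduction with NaBH4 in MeOH at −20 °C would give racemic 4-[(3E)-5-hydroxy-3-methylpent-3-en-1-yn-1-yl]-3,5,5-trimethylcyclohex-3-en-1-ol F5. Lipase-catalysed acylation (Burkholderia cepacia lipase, vinyl acetate, MTBE, 30 °C) esterifies the primary alcohol of both enantiomers and should acylate the secondary alcohol of the R enantiomer faster. This would give (1R)-4-[(3E)-5-acetoxy-3-methylpent-3-en-1-yn-1-yl]-3,5,5-trimethylcyclohex-3-en-1-yl acetate F6 beside (2E)-5-[(4S)-4-hydroxy-2,6,6-trimethylcyclohex-1-en-1-yl]-3-methylpent-2-en-4-yn-1-yl acetate F7. After chromatographic separation, methanolysis of F6 (K2CO3, MeOH, 0 °C) would give 11.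

Step 11. The acid may ionise the secondary allylic ring alcohol (loss or epimerisation of the 3′-hydroxyl, attack of phosphine on the ring), and the double-bond geometry may scramble in the pentadienyl cation. The fallback inverts the polarity of the last coupling so that the ε ring never meets acid. It sets out from 14 and 20 and returns at 23. Horner–Wadsworth–Emmons reaction of 14 with diethyl (cyanomethyl)phosphonate (NaH, THF, 0 °C → rt) would give (2E,4E)-5-[(1R,4R)-4-hydroxy-2,6,6-trimethylcyclohex-2-en-1-yl]-3-methylpenta-2,4-dienenitrile F8. Reduction with i-Bu2AlH (CH2Cl2, −78 °C) and mild hydrolysis would give (2E,4E)-5-[(1R,4R)-4-hydroxy-2,6,6-trimethylcyclohex-2-en-1-yl]-3-methylpenta-2,4-dienal F9. Aldehyde 20 would be reduced with NaBH4 (EtOH, 0 °C) to (2E,4E,6E,8E,10E)-13-[(4R)-4-hydroxy-2,6,6-trimethylcyclohex-1-en-1-yl]-2,7,11-trimethyltrideca-2,4,6,8,10-pentaen-12-yn-1-ol F10. Ph3P·HBr (CH2Cl2, 0 °C) would convert F10 into [(2E,4E,6E,8E,10E)-13-[(4R)-4-hydroxy-2,6,6-trimethylcyclohex-1-en-1-yl]-2,7,11-trimethyltrideca-2,4,6,8,10-pentaen-12-yn-1-yl](triphenyl)phosphonium bromide F11. Wittig reaction of F11 with F9 (NaOMe, MeOH/CH2Cl2, then brief warming) would give 23.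

**Further compounds**
F1 | step 5 | 4-{[tert-butyl(dimethyl)silyl]oxy}-2,6,6-trimethylcyclohexa-1,4-diene-1-carbaldehyde | CC1=C(C=O)C(C)(C)C=C(O[Si](C)(C)C(C)(C)C)C1
F2 | step 5 | tert-butyl[(4-ethynyl-3,3,5-trimethylcyclohexa-1,4-dien-1-yl)oxy]dimethylsilane | CC1=C(C#C)C(C)(C)C=C(O[Si](C)(C)C(C)(C)C)C1
F3 | step 5 | tert-butyl(but-2-yn-1-yloxy)dimethylsilane | CC#CCO[Si](C)(C)C(C)(C)C
F4 | step 5 | tert-butyl{[(2E)-3-iodobut-2-en-1-yl]oxy}dimethylsilane | C/C(I)=C\CO[Si](C)(C)C(C)(C)C
F5 | step 7 | racemic 4-[(3E)-5-hydroxy-3-methylpent-3-en-1-yn-1-yl]-3,5,5-trimethylcyclohex-3-en-1-ol | CC1=C(C#C/C(C)=C/CO)C(C)(C)CC(O)C1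
F6 | step 7 | (1R)-4-[(3E)-5-acetoxy-3-methylpent-3-en-1-yn-1-yl]-3,5,5-trimethylcyclohex-3-en-1-yl acetate | CC(=O)OC/C=C(\C)C#CC1=C(C)C[C@@H](OC(C)=O)CC1(C)C
F7 | step 7 | (2E)-5-[(4S)-4-hydroxy-2,6,6-trimethylcyclohex-1-en-1-yl]-3-methylpent-2-en-4-yn-1-yl acetate | CC(=O)OC/C=C(\C)C#CC1=C(C)C[C@H](O)CC1(C)C
F8 | step 11 | (2E,4E)-5-[(1R,4R)-4-hydroxy-2,6,6-trimethylcyclohex-2-en-1-yl]-3-methylpenta-2,4-dienenitrile | CC1=C[C@H](O)CC(C)(C)[C@H]1/C=C/C(C)=C/C#N
F9 | step 11 | (2E,4E)-5-[(1R,4R)-4-hydroxy-2,6,6-trimethylcyclohex-2-en-1-yl]-3-methylpenta-2,4-dienal | CC1=C[C@H](O)CC(C)(C)[C@H]1/C=C/C(C)=C/C=O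
F10 | step 11 | (2E,4E,6E,8E,10E)-13-[(4R)-4-hydroxy-2,6,6-trimethylcyclohex-1-en-1-yl]-2,7,11-trimethyltrideca-2,4,6,8,10-pentaen-12-yn-1-ol | OC/C(C)=C/C=C/C=C(C)/C=C/C=C(\C)C#CC1=C(C)C[C@@H](O)CC1(C)C
F11 | step 11 | [(2E,4E,6E,8E,10E)-13-[(4R)-4-hydroxy-2,6,6-trimethylcyclohex-1-en-1-yl]-2,7,11-trimethyltrideca-2,4,6,8,10-pentaen-12-yn-1-yl](triphenyl)phosphonium bromide | [Br-].c1ccccc1[P+](c1ccccc1)(c1ccccc1)C/C(C)=C/C=C/C=C(C)/C=C/C=C(\C)C#CC1=C(C)C[C@@H](O)CC1(C)C
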